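Ring B is built by a two-carbon ring expansion of a diquinane. The feature used is that the ketone carbon C7 and the aroyloxy carbon C6 of the seven-membered ring B are neighbours, flanked by the methyl carbinol carbon C8 and the fusion carbon C5. Irradiation of bicyclo[3.3.0]octenone 16, whose C5=C8 enone bond already carries ring A, the quaternary C1 methyl and the silyl-protected C4 carbinol, with acetylene forms C5–C6 and C7–C8 in one operation. Thermal opening of the cyclobutene then breaks C5–C8 and gives the ring B dienone, so that C5 to C9 are all left sp2 for the later oxygenation and reduction.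

Key step: step 9

Remark on numbering: atom labels follow the daucane skeleton of the target. Ring A is C1 (quaternary, methyl), C2, C3, C4 (carbinol, isopropyl), C5 (fusion CH). Ring B is C1, C5, C6 (aroyloxy), C7 (ketone), C8 (methyl carbinol), C9 (secondary carbinol), C10. "Upper face" is the face of H5 in the target; the C1 methyl, the C4 oxygen and the C8 methyl lie on the lower face, and the oxygens on C6, C8 and C9 on the upper face.

Step 1
Reactants: 1 3-methylbut-1-yne; 2 paraformaldehyde
Product: 4 4-methylpent-2-yn-1-ol, via lithium 3-methylbut-1-yn-1-ide 3 (not isolated)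
Conditions: n-BuLi, THF, −78 °C; then (CH2O)n, −78 °C → rt; H2O
Reagents that add atoms: none
Why: Hydroxymethylation of a lithium acetylide with formaldehyde is a standard alkynylation and creates no stereocentre.

Step 2
Reactants: 4 4-methylpent-2-yn-1-ol
Product: 6 (2Z)-3-iodo-4-methylpent-2-en-1-ol, via sodium alkenylalanate 5 (not isolated)
Conditions: NaAlH2(OCH2CH2OMe)2, THF, 0 °C → rt; then I2, THF, −78 → 0 °C
Reagents that add atoms: iodine, II
Why: Alkoxide-directed trans-hydroalumination of a propargylic alcohol places aluminium on C3 inside a five-membered ring, and iodinolysis with retention gives the iodide with iodine cis to CH2OH, so the isopropyl group is locked trans to the carbinol carbon.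

Step 3
Reactants: 6 (2Z)-3-iodo-4-methylpent-2-en-1-ol; 7 4-bromo-2-methylbut-1-ene
Product: 9 (2E)-6-methyl-3-(propan-2-yl)hepta-2,6-dien-1-ol, via (3-methylbut-3-en-1-yl)zinc bromide 8 (not isolated)
Conditions: 7, Zn, LiCl, THF, 50 °C; then 6, Pd(dppf)Cl2 (5 mol %), THF, 50 °C (8 in excess)
Reagents that add atoms: none
Why: Negishi coupling of an alkenyl iodide with a primary alkylzinc halide proceeds with retention of alkene geometry and tolerates the free alcohol when the zinc reagent is in excess, so the trisubstituted alkene should form as a single geometric isomer.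

Step 4
Reactants: 9 (2E)-6-methyl-3-(propan-2-yl)hepta-2,6-dien-1-ol
Product: 10 [(2R,3R)-3-(3-methylbut-3-en-1-yl)-3-(propan-2-yl)oxiran-2-yl]methanol
Conditions: Ti(OiPr)4 (10 mol %), D-(−)-diethyl tartrate (12 mol %), t-BuOOH, 4 Å molecular sieves, CH2Cl2, −20 °C
Reagents that add atoms: tert-butyl hydroperoxide, CC(C)(C)OO
Why: Sharpless asymmetric epoxidation with the D-(−)-tartrate delivers oxygen to the face that makes the quaternary epoxide carbon (R), and the substrate has only a primary chain cis to CH2OH (the nerol pattern), which is the substitution that gives reliably high enantioselectivity.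

Step 5
Reactants: 10 [(2R,3R)-3-(3-methylbut-3-en-1-yl)-3-(propan-2-yl)oxiran-2-yl]methanol
Product: 11 (2R,3S)-3-(chloromethyl)-2-(3-methylbut-3-en-1-yl)-2-(propan-2-yl)oxirane
Conditions: PPh3, CCl4, NaHCO3, 75 °C
Reagents that add atoms: tetrachloromethane, ClC(Cl)(Cl)Cl
Why: Appel chlorination of the primary alcohol under buffered conditions leaves the epoxide and both stereocentres untouched (the descriptor of the CH carbon changes only because CH2Cl outranks the ring carbon).

Step 6
Reactants: 11 (2R,3S)-3-(chloromethyl)-2-(3-methylbut-3-en-1-yl)-2-(propan-2-yl)oxirane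
Product: 13 (4R)-7-methyl-4-(propan-2-yl)oct-7-en-2-yn-4-ol, via dilithium alkynide alkoxide 12 (not isolated)
Conditions: n-BuLi (3.1 equiv), THF, −78 → −30 °C; then MeI, DMPU, −78 → 0 °C; H2O
Reagents that add atoms: iodomethane, CI
Why: Base-induced fragmentation of a 2,3-epoxy chloride (deprotonation next to chlorine, β-opening of the epoxide, loss of HCl) gives the propargylic alkoxide with the C–O bond of the quaternary carbon intact, and the lithium alkynide made by the third equivalent of base is C-methylated far faster than the hindered tertiary lithium alkoxide.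

Step 7
Reactants: 13 (4R)-7-methyl-4-(propan-2-yl)oct-7-en-2-yn-4-ol
Product: 14 triethyl{[(4R)-7-methyl-4-(propan-2-yl)oct-7-en-2-yn-4-yl]oxy}silane
Conditions: Et3SiOTf, 2,6-lutidine, CH2Cl2, −78 → 0 °C
Reagents that add atoms: triethylsilyl trifluoromethanesulfonate, CC[Si](CC)(CC)OS(=O)(=O)C(F)(F)F
Why: Silyl triflates silylate hindered tertiary alcohols, and the ether masks the carbinol through the cobalt, photochemical and thermal steps.

Step 8
Reactants: 14 triethyl{[(4R)-7-methyl-4-(propan-2-yl)oct-7-en-2-yn-4-yl]oxy}silane
Product: 16 (4R,6aR)-3,6a-dimethyl-4-(propan-2-yl)-4-[(triethylsilyl)oxy]-4,5,6,6a-tetrahydropentalen-2(1H)-one, via hexacarbonyldicobalt alkyne complex 15 (not isolated)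
Conditions: Co2(CO)8, CH2Cl2, rt; then N-methylmorpholine N-oxide, CH2Cl2, rt → 40 °C
Reagents that add atoms: dicobalt octacarbonyl (gives one CO), O=C=[Co](=C=O)(=C=O)(=C=O)[Co](=C=O)(=C=O)(=C=O)=C=O
Why: The intramolecular Pauson–Khand reaction of the 1,6-enyne forms ring A and the cyclopentenone together, and the C4 centre controls the new quaternary C1 because propargylic silyloxy groups are known to take the exo position next to the ring-fusion substituent (here the methyl), although the competing isopropyl group makes the level of selectivity uncertain and the diastereomers may need separation.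

Step 9
Reactants: 16 (4R,6aR)-3,6a-dimethyl-4-(propan-2-yl)-4-[(triethylsilyl)oxy]-4,5,6,6a-tetrahydropentalen-2(1H)-one; 17 acetylene
Product: 18 4,7-dimethyl-10-(propan-2-yl)-10-[(triethylsilyl)oxy]tricyclo[5.3.0.0^{1,4}]dec-2-en-5-one (cyclobutene C6=C7 bonded to C5 and C8, cis-fused to the cyclopentanone on the face of the C1 methyl)
Conditions: C2H2 (saturated, continuous stream), THF, −70 °C, hν (Hg lamp, uranium-glass filter, λ > 340 nm)
Reagents that add atoms: none
Why: Excitation of the enone and intersystem crossing give the twisted triplet, which adds to acetylene stepwise through a 1,4-diradical, the first bond forming at C5 or C8 and the second after spin inversion, as in the known [2+2] photocycloadditions of cyclopent-2-enones with acetylene. The four-membered ring closes by recombination of that 1,4-diradical across the former C5=C8 π bond. The two new stereocentres C5 and C8 are fixed by strain alone, since the cyclobutene can only be cis-fused to the cyclopentanone and C5 can only bond on the face of the C1 methyl (a trans-fused diquinane is prohibitively strained), and both centres become sp2 again in step 10. Acetylene is symmetrical, so no regiochemistry arises. The selectivity needed is cross-addition over enone dimerisation and over secondary photolysis of the β,γ-unsaturated ketone product; it is secured by the large excess of dissolved acetylene at low temperature, by the fully substituted enone, which resists dimerisation, and by the long-wavelength filter.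

Step 10
Reactants: 18 cyclobutene-fused tricyclic ketone
Product: 19 4-(triethylsilyloxy)dauca-5,7-dien-9-one (C1 methyl and C4 OSiEt3 cis)
Conditions: PhMe (0.01 M), sealed tube, 190 °C
Reagents that add atoms: none
Why: Strain-driven electrocyclic opening of the cis-fused cyclobutene, known for bicyclo[3.2.0]hept-6-en-2-ones where the C9 carbonyl weakens the C5–C8 bond, cleaves the former enone bond and leaves the two acetylene carbons inside a cyclohepta-2,4-dienone; no stereocentre is formed.

Step 11
Reactants: 19 4-(triethylsilyloxy)dauca-5,7-dien-9-one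
Product: 20 7,8-epoxy-4-(triethylsilyloxy)dauc-5-en-9-one (epoxide drawn on the upper face; either face serves)
Conditions: 30% H2O2, NaOH, MeOH, 0 °C
Reagents that add atoms: hydrogen peroxide, OO
Why: In this Weitz–Scheffer epoxidation the hydroperoxide anion adds 1,4 to the unhindered C7, not 1,6 to the fully substituted C5, and the enolate closes the C7–C8 epoxide as with carvone; the face is immaterial because C8 and C7 are flattened again in steps 12 and 13.

Step 12
Reactants: 20 7,8-epoxy-4-(triethylsilyloxy)dauc-5-en-9-one
Product: 21 4-(triethylsilyloxy)dauca-5,8-dien-7-ol (C7 configuration follows the epoxide and is of no consequence)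
Conditions: N2H4·H2O, AcOH (cat.), MeOH, 0 °C → rt
Reagents that add atoms: none
Why: In the Wharton transposition the epoxy hydrazone fragments with loss of N2 to the allylic alcohol, which moves the oxygen from C9 to C7 and the double bond to C8=C9.

Step 13
Reactants: 21 4-(triethylsilyloxy)dauca-5,8-dien-7-ol
Product: 22 4-(triethylsilyloxy)dauca-5,8-dien-7-one
Conditions: MnO2, CH2Cl2, rt
Reagents that add atoms: none
Why: MnO2 oxidises the doubly allylic secondary alcohol to the cross-conjugated dienone, which now carries the ketone on C7 where the target has it.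

Step 14
Reactants: 22 4-(triethylsilyloxy)dauca-5,8-dien-7-one
Product: 23 8,9-dihydroxy-4-(triethylsilyloxy)dauc-5-en-7-one (8-OH and 9-OH cis, both on the upper face)
Conditions: OsO4 (5 mol %), N-methylmorpholine N-oxide, acetone/H2O, rt
Reagents that add atoms: N-methylmorpholine N-oxide, C[N+]1([O-])CCOCC1; water, O
Why: Catalytic osmium tetroxide dihydroxylation is suprafacial and should occur at the less hindered C8=C9 bond (C5=C6 is flanked by two quaternary carbons) and on the upper face, anti to the pseudoaxial C1 methyl that stands 1,3 to C9, as in the osmylation of steroidal 2-enes anti to the angular methyl; C8 and C9 are set together.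

Step 15
Reactants: 23 8,9-dihydroxy-4-(triethylsilyloxy)dauc-5-en-7-one
Product: 24 8,9-dihydroxy-4-(triethylsilyloxy)daucan-7-one (H5 on the upper face, trans ring fusion)
Conditions: H2 (1–20 bar), [Ir(cod)(PCy3)(py)]PF6 (10 mol %), CH2Cl2, rt
Reagents that add atoms: none
Why: In this hydroxyl-directed homogeneous hydrogenation the cationic iridium catalyst binds the upper-face C8 and C9 hydroxyls and delivers H2 to the same face of the C5=C6 enone bond, which is also the face away from the C1 methyl and the C4 silyloxy group, so H5 ends up trans to the angular methyl.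

Step 16
Reactants: 24 8,9-dihydroxy-4-(triethylsilyloxy)daucan-7-one
Product: 25 4,8,9-tris(triethylsilyloxy)daucan-7-one
Conditions: Et3SiOTf, 2,6-lutidine, CH2Cl2, −78 → 0 °C
Reagents that add atoms: triethylsilyl trifluoromethanesulfonate, CC[Si](CC)(CC)OS(=O)(=O)C(F)(F)F
Why: The silyl triflate caps the secondary C9 and tertiary C8 hydroxyls (any silyl enol ether, possible only towards C6, is hydrolysed on work-up), which blocks retro-aldol cleavage and silyl migration in the basic step that follows.

Step 17
Reactants: 25 4,8,9-tris(triethylsilyloxy)daucan-7-one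
Product: 27 6-hydroxy-4,8,9-tris(triethylsilyloxy)daucan-7-one (6-OH on the upper face), via potassium enolate 26 (not isolated)
Conditions: KN(SiMe3)2, THF, −78 °C; then 2-(phenylsulfonyl)-3-phenyloxaziridine, −78 °C; AcOH
Reagents that add atoms: 2-(phenylsulfonyl)-3-phenyloxaziridine, O=S(=O)(c1ccccc1)N1OC1c1ccccc1
Why: Enolisation can occur only towards C6 because C8 is fully substituted, and oxygen transfer from the N-sulfonyloxaziridine to the enolate should come from the upper face, anti to the pseudoaxial C1 methyl, giving the equatorial C6 hydroxyl cis to H5, which is also the epimer expected on equilibration.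

Step 18
Reactants: 28 4-hydroxybenzoic acid
Product: 30 4-[(tert-butyldimethylsilyl)oxy]benzoic acid, via tert-butyldimethylsilyl 4-[(tert-butyldimethylsilyl)oxy]benzoate 29 (not isolated)
Conditions: t-BuMe2SiCl (2.4 equiv), imidazole, DMF, rt; then AcOH/THF/H2O, rt
Reagents that add atoms: tert-butyldimethylsilyl chloride, CC(C)(C)[Si](C)(C)Cl
Why: Exhaustive silylation followed by selective hydrolysis of the labile silyl ester leaves the phenol as a silyl ether that the last step removes together with the other silyl groups.

Step 19
Reactants: 27 6-hydroxy-4,8,9-tris(triethylsilyloxy)daucan-7-one; 30 4-[(tert-butyldimethylsilyl)oxy]benzoic acid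
Product: 31 6-{4-[(tert-butyldimethylsilyl)oxy]benzoyloxy}-4,8,9-tris(triethylsilyloxy)daucan-7-one
Conditions: DCC, DMAP, CH2Cl2, rt
Reagents that add atoms: none
Why: Steglich esterification acylates the only free hydroxyl, the secondary C6–OH, with retention at C6.

Step 20
Reactants: 31 6-{4-[(tert-butyldimethylsilyl)oxy]benzoyloxy}-4,8,9-tris(triethylsilyloxy)daucan-7-one
Product: 32 CNP0241001.1, 4,8,9-trihydroxy-6-(4-hydroxybenzoyloxy)daucan-7-one
Conditions: HF·pyridine, pyridine, THF, 0 °C → rt
Reagents that add atoms: none
Why: Fluoride cleaves the aryl silyl ether and the three triethylsilyl ethers under buffered, weakly acidic conditions that spare the ester, the ketol and the β-hydroxy ketone, and no stereocentre is touched.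

Compound list
1 | 3-methylbut-1-yne | CC(C)C#C | starting material
2 | paraformaldehyde (formaldehyde equivalent) | C=O | starting material
3 | lithium 3-methylbut-1-yn-1-ide | CC(C)C#C[Li] | intermediate (not isolated)
4 | 4-methylpent-2-yn-1-ol | CC(C)C#CCO | intermediate
5 | sodium 2,2-bis(2-methoxyethoxy)-3-(propan-2-yl)-2,5-dihydro-1,2-oxaluminol-2-uide (cyclic alkenylalanate) | CC(C)C1=CCO[Al-]1(OCCOC)OCCOC.[Na+] | intermediate (not isolated)
6 | (2Z)-3-iodo-4-methylpent-2-en-1-ol | OC/C=C(/C(C)C)I | intermediate
7 | 4-bromo-2-methylbut-1-ene | C=C(C)CCBr | starting material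
8 | (3-methylbut-3-en-1-yl)zinc bromide | C=C(C)CC[Zn]Br | intermediate (not isolated)
9 | (2E)-6-methyl-3-(propan-2-yl)hepta-2,6-dien-1-ol | OC/C=C(/C(C)C)CCC(C)=C | intermediate
10 | [(2R,3R)-3-(3-methylbut-3-en-1-yl)-3-(propan-2-yl)oxiran-2-yl]methanol | CC(C)[C@@]1(CCC(C)=C)O[C@@H]1CO | intermediate
11 | (2R,3S)-3-(chloromethyl)-2-(3-methylbut-3-en-1-yl)-2-(propan-2-yl)oxirane | CC(C)[C@@]1(CCC(C)=C)O[C@@H]1CCl | intermediate
12 | dilithium salt (alkynide and alkoxide) of (3R)-6-methyl-3-(propan-2-yl)hept-6-en-1-yn-3-ol | CC(C)[C@](O[Li])(CCC(C)=C)C#C[Li] | intermediate (not isolated)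
13 | (4R)-7-methyl-4-(propan-2-yl)oct-7-en-2-yn-4-ol | CC(C)[C@](O)(CCC(C)=C)C#CC | intermediate
14 | triethyl{[(4R)-7-methyl-4-(propan-2-yl)oct-7-en-2-yn-4-yl]oxy}silane | CC(C)[C@](O[Si](CC)(CC)CC)(CCC(C)=C)C#CC | intermediate
15 | hexacarbonyldicobalt complex of alkyne 14 | CC12C3([C@@](O[Si](CC)(CC)CC)(CCC(C)=C)C(C)C)[Co]1(=C=O)(=C=O)(=C=O)[Co]23(=C=O)(=C=O)=C=O | intermediate (not isolated)
16 | (4R,6aR)-3,6a-dimethyl-4-(propan-2-yl)-4-[(triethylsilyl)oxy]-4,5,6,6a-tetrahydropentalen-2(1H)-one | CC(C)[C@]1(O[Si](CC)(CC)CC)CC[C@]2(C)CC(=O)C(C)=C12 | intermediate (key-step precursor)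
17 | acetylene | C#C | starting material
18 | 4,7-dimethyl-10-(propan-2-yl)-10-[(triethylsilyl)oxy]tricyclo[5.3.0.0^{1,4}]dec-2-en-5-one, cyclobutene cis-fused on the face of the C1 methyl | CC(C)[C@]1(O[Si](CC)(CC)CC)CC[C@]2(C)CC(=O)[C@@]3(C)C=C[C@@]123 | intermediate (key-step product)
19 | 4-(triethylsilyloxy)dauca-5,7-dien-9-one | CC(C)[C@]1(O[Si](CC)(CC)CC)CC[C@]2(C)CC(=O)C(C)=CC=C12 | intermediate
20 | 7,8-epoxy-4-(triethylsilyloxy)dauc-5-en-9-one (upper-face epoxide drawn) | CC(C)[C@]1(O[Si](CC)(CC)CC)CC[C@]2(C)CC(=O)[C@]3(C)O[C@@H]3C=C12 | intermediate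
21 | 4-(triethylsilyloxy)dauca-5,8-dien-7-ol (upper-face 7-OH drawn) | CC(C)[C@]1(O[Si](CC)(CC)CC)CC[C@]2(C)CC=C(C)[C@H](O)C=C12 | intermediate
22 | 4-(triethylsilyloxy)dauca-5,8-dien-7-one | CC(C)[C@]1(O[Si](CC)(CC)CC)CC[C@]2(C)CC=C(C)C(=O)C=C12 | intermediate
23 | 8,9-dihydroxy-4-(triethylsilyloxy)dauc-5-en-7-one | CC(C)[C@]1(O[Si](CC)(CC)CC)CC[C@]2(C)C[C@H](O)[C@](C)(O)C(=O)C=C12 | intermediate
24 | 8,9-dihydroxy-4-(triethylsilyloxy)daucan-7-one | CC(C)[C@]1(O[Si](CC)(CC)CC)CC[C@]2(C)C[C@H](O)[C@](C)(O)C(=O)C[C@H]21 | intermediate
25 | 4,8,9-tris(triethylsilyloxy)daucan-7-one | CC(C)[C@]1(O[Si](CC)(CC)CC)CC[C@]2(C)C[C@H](O[Si](CC)(CC)CC)[C@](C)(O[Si](CC)(CC)CC)C(=O)C[C@H]21 | intermediate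
26 | potassium enolate (C6=C7–OK) of 25 | CC(C)[C@]1(O[Si](CC)(CC)CC)CC[C@]2(C)C[C@H](O[Si](CC)(CC)CC)[C@](C)(O[Si](CC)(CC)CC)C(O[K])=C[C@H]21 | intermediate (not isolated)
27 | 6-hydroxy-4,8,9-tris(triethylsilyloxy)daucan-7-one | CC(C)[C@]1(O[Si](CC)(CC)CC)CC[C@]2(C)C[C@H](O[Si](CC)(CC)CC)[C@](C)(O[Si](CC)(CC)CC)C(=O)[C@H](O)[C@H]21 | intermediate
28 | 4-hydroxybenzoic acid | OC(=O)c1ccc(O)cc1 | starting material
29 | tert-butyldimethylsilyl 4-[(tert-butyldimethylsilyl)oxy]benzoate | CC(C)(C)[Si](C)(C)OC(=O)c1ccc(O[Si](C)(C)C(C)(C)C)cc1 | intermediate (not isolated)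
30 | 4-[(tert-butyldimethylsilyl)oxy]benzoic acid | CC(C)(C)[Si](C)(C)Oc1ccc(cc1)C(=O)O | intermediate
31 | 6-{4-[(tert-butyldimethylsilyl)oxy]benzoyloxy}-4,8,9-tris(triethylsilyloxy)daucan-7-one | CC(C)[C@]1(O[Si](CC)(CC)CC)CC[C@]2(C)C[C@H](O[Si](CC)(CC)CC)[C@](C)(O[Si](CC)(CC)CC)C(=O)[C@H](OC(=O)c3ccc(O[Si](C)(C)C(C)(C)C)cc3)[C@H]21 | intermediate
32 | CNP0241001.1, 4,8,9-trihydroxy-6-(4-hydroxybenzoyloxy)daucan-7-one | CC(C)[C@]1(O)CC[C@]2(C)C[C@H](O)[C@](C)(O)C(=O)[C@H](OC(=O)c3ccc(O)cc3)[C@H]21 | target

Total step count: 20. Longest linear sequence: 19 steps (steps 1–17, 19 and 20, from 3-methylbut-1-yne 1); step 18 is a one-step side branch.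

Steps most likely to fail

Step 8 (Pauson–Khand cyclisation). What may go wrong is alkene insertion on the wrong face of the cobalt–alkyne complex, so that the quaternary C1 forms with its methyl trans to the silyloxy group. The other failure mode is slow insertion of the 1,1-disubstituted alkene, with loss of the complex. The fallback sets out from enyne 14 and returns at enone 16, and it replaces substrate control by catalyst control. Enyne 14 would be cyclocarbonylated under CO (1 atm) with a cationic rhodium catalyst made from [Rh(CO)2Cl]2, AgOTf and a single enantiomer of BINAP in THF at 60–80 °C. Both ligand antipodes are available, so the one matched to the C4 centre can be chosen to reinforce or override its bias. This gives 16 directly and no new compound arises (F0).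

Step 9 (photocycloaddition). What may go wrong is slow bond formation at the congested C5, whose reacting lower face is flanked by the C1 methyl and the C4 silyloxy group, so that the excited enone decays unproductively. On long irradiation the β,γ-unsaturated ketone product may also suffer a 1,3-acyl shift. The fallback sets out from enone 16 and returns at cyclobutene 18, using an acetylene equivalent. Enone 16 would be irradiated through Pyrex in CH2Cl2 at −20 °C with a large excess of (E)-1,2-dichloroethene. Alkenes trap triplet cyclopentenones more efficiently than acetylene, and the saturated product, the dichlorocyclobutane adduct F1 (mixed chloride configurations), has no β,γ-unsaturation to react further. Reductive 1,2-elimination with activated Zn in EtOH at 70 °C would then give 18.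

Step 15 (directed hydrogenation). What may go wrong is deactivation of the iridium catalyst before turnover at the hindered trisubstituted enone bond, or delivery of hydrogen to the lower face. The fallback sets out from enone diol 23 and returns at hydroxy ketone 27, replacing steps 15–17. Compound 23, which has no enolisable position, would first be silylated (Et3SiOTf, 2,6-lutidine, CH2Cl2) to 4,8,9-tris(triethylsilyloxy)dauc-5-en-7-one F2. A manganese-catalysed hydrogen-atom-transfer reductive hydroxylation would follow (Mn(dpm)3 cat., PhSiH3, O2, i-PrOH/CH2Cl2, 0 °C; then P(OEt)3). The small hydrogen-atom donor should add H to C5 from the upper face, since the lower face carries the C1 methyl and the C4 silyloxy group, and the resulting C6 radical is trapped by O2 to give 27.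

Further compounds
F0 | step 8 | none | none
F1 | step 9 | 2,3-dichloro-4,7-dimethyl-10-(propan-2-yl)-10-[(triethylsilyl)oxy]tricyclo[5.3.0.0^{1,4}]decan-5-one (chloride configurations mixed) | CC(C)[C@]1(O[Si](CC)(CC)CC)CC[C@]2(C)CC(=O)[C@@]3(C)C(Cl)C(Cl)[C@@]123
F2 | step 15 | 4,8,9-tris(triethylsilyloxy)dauc-5-en-7-one | CC(C)[C@]1(O[Si](CC)(CC)CC)CC[C@]2(C)C[C@H](O[Si](CC)(CC)CC)[C@](C)(O[Si](CC)(CC)CC)C(=O)C=C12
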